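## The problem

Compound 10 is a 4-phenylchroman-2-one: a six-membered aryl lactone (O1–C2–C3–C4) fused at C4a/C8a to a phloroglucinol-type ring A. Ring A carries free hydroxyls at C5 and C7 and an (E)-3-(3,4-dihydroxyphenyl)propenoyl group at C8. The only stereocentre is the diarylmethine C4 (R). Nothing else in the molecule can direct it, so it must come from a chiral catalyst; it controls nothing in turn, the E enone being the only other stereochemical element. The three oxygens of ring A are all different and C6 and C8 are both activated, so the acyl group has to be placed at C8 and kept there. If the lactone opens while O5 is free, reclosure on O5 turns the 8-acyl into the 6-acyl isomer. The lactone is opened by hydroxide, alkoxide or acidic alcohols; the enone with its ortho hydroxyl closes to a flavanone under base or strong acid and does not survive hydrogenation; the catechol is easily oxidised; and C6 of the free phenol is attacked by carbon electrophiles. What invites a short route is the aryl ketone at C8, flanked by O1 and O7: its carbonyl carbon joins aromatic C8 to a trans styryl unit, the pattern left when an aryl iodide, carbon monoxide and a styrene are coupled.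

## Retrosynthesis

**10 from 9 (four O–benzyl bonds).** The phenols are masked as benzyl ethers in 9. Benzyl is chosen because BCl3 with pentamethylbenzene removes it at −78 °C with no nucleophile, base or hydrogen present, so the lactone stays closed and the enone is left alone. Methoxymethyl ethers would need acid in an alcohol or water, which opens the lactone and releases formaldehyde next to the nucleophilic C6. Methyl ethers need harsher Lewis acid. Benzyl also lets the route start from purchased 1 and 7.

**9 from 6, 8 and carbon monoxide (C8–C(=O) and C(=O)–Cα).** Both bonds of the ketone are cut at once, leaving aryl iodide 6 and styrene 8. The neighbouring options are weaker. An aldol condensation of a C8 methyl ketone needs hydroxide, which opens the lactone. A Friedel–Crafts acylation of ring A would not distinguish C6 from C8 and would expose the benzyl ethers to strong Lewis acid. The carbonylative coupling runs with a tertiary amine as the only base. The forward reaction has to favour CO insertion over direct arylation of the alkene, give the E enone, and leave the lactone and C4 untouched.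

**6 from 5 (C8–I).** The iodide is introduced by electrophilic substitution on lactone 5. The lactone stage is chosen deliberately: there O1 is acylated and a poor donor. C8 is para to the C5 ether oxygen and ortho to the C7 ether oxygen, whereas C6 is para only to O1 and lies between two benzyloxy groups. At the lactol stage O1 would be a full ether donor and would steer the electrophile to C6.

**5 from 4, and 4 from 1 and 2 (C4–C4a and O1–C2; C2 oxidation level).** Lactone 5 is the oxidation product of lactol 4. Lactol 4 is cut into phenol 1 and enal 2: the ortho carbon of the phenol adds to C-β of the enal and the phenolic oxygen closes on the aldehyde. Iminium catalysis with a diarylprolinol silyl ether makes this addition enantioselective, so ring, lactol carbon and stereocentre come from two purchased compounds in one operation. The two ortho positions of 1 are equivalent, so no regiochemical question arises here.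

**8 from 7 (C=C).** The styrene is the methylenation product of purchased aldehyde 7. It is made just before use, since electron-rich styrenes polymerise on storage.

## Roads not taken

**Alternative 1:** Ring A itself is cut (C4a–C5, C5–C6, C8–C8a) and rebuilt by a Danheiser benzannulation. Heating cyclobutenone A2 would open it to a vinylketene, which adds to the chiral siloxyalkyne A3. Four-electron ring opening and six-electron closure would then give the pentasubstituted phenol A1, with the C4 stereocentre already on the side chain.
- Merits: every substituent of ring A is placed by the connectivity of the partners. The C6/C8 question never arises, and the C8 carbon arrives as a masked acetyl group.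
- Weak points: A3 is a chiral ynol silyl ether that needs its own multi-step synthesis. A1 is still far from 10: the side arm must be oxidised and lactonised onto O1 after selective desilylation, the carbinol oxidised, and the enone built by base-mediated aldol condensation next to an aryl lactone. The C7 ethyl ether must then be cleaved under conditions that lactone, enone and catechol are unlikely to survive.
- Comparison: this road is better on regiochemical certainty. Against that the chosen plan sets six steps from purchased compounds and a regiochemistry that rests on a known preference and can be secured by iodinating before the annulation.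

**Alternative 2:** The lactone carbonyl is cut out (C2–C3 and C2–O1), with C2 from CO and the C4 hydrogen from a palladium hydride. Phenol A5 would be treated with Pd(OAc)2, a chiral bisphosphine, CO and H2. Hydride would add to the diaryl-substituted carbon, CO would insert into the primary alkyl–palladium bond, and the phenol would capture the acyl group to give A4.
- Merits: ring closure and stereocentre in one catalytic step, the correct lactone oxidation level without a separate oxidation, and an acetyl group already at C8.
- Weak points: the catalyst must tell apart the two aryl groups of a 1,1-diarylethene, for which no reliable enantioselective version is at hand. Hydride addition in the other sense leads to a five-membered benzofuranone. A5 carries the same regiochemical problem back into its own synthesis. The enone would again need a hydroxide-mediated condensation, and four methyl ethers would have to be cleaved at the end.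
- Comparison: equal in using CO as a building block and better in fixing the acyl position early. The chosen plan sets against it a stereocentre made by well-studied iminium catalysis and an enone formed without base strong enough to open the lactone.

**Alternative 3:** The cut is C3–C4 and O1–C2, a (4+2) annulation. Base would release an ortho-quinone methide from sulfone A7, and a chiral N-heterocyclic carbene would turn 4-nitrophenyl acetate A8 into an azolium enolate. Conjugate addition at the exocyclic carbon and O-acylation would give lactone A6.
- Merits: convergent, and it delivers the lactone directly, saving the chromium oxidation of the chosen route.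
- Weak points: the unsubstituted acetate-derived enolate is the least selective member of its class. The base and the released 4-nitrophenoxide can open the product lactone. A7 costs an extra three-component step. A6 still needs functionalisation at C8, so the regiochemical question is not removed, and the methyl ethers remain a late liability.
- Comparison: this road is as good as steps 1 and 2 of the chosen plan in step count and better in avoiding hexavalent chromium. The chosen plan sets against it a purchased enal, an established catalyst class for exactly this phenol type, and protecting groups that come off cold.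

Key step: step 5

Remark: lactol 4 is an equilibrating pair of C2 epimers (with its open form 3) and is carried as such, since that centre is removed in step 2.

## Route

**Step 1**
Reactants: 1 3,5-bis(benzyloxy)phenol; 2 (E)-cinnamaldehyde
Product: 4 (4R)-5,7-bis(benzyloxy)-4-phenylchroman-2-ol (mixture of C2 epimers), via open-chain (R)-3-aryl-3-phenylpropanal 3 (not isolated)
Conditions: (R)-2-[diphenyl(trimethylsilyloxy)methyl]pyrrolidine (20 mol %), PhCO2H (20 mol %), toluene, 0 °C → rt
Reagents that add atoms: none
Why: Iminium-catalysed asymmetric Friedel–Crafts alkylation with hemiacetal closure, known for electron-rich phenols and enals. In the E,s-trans iminium ion of 2 the diphenyl(silyloxy)methyl group of the (R)-catalyst covers the Si face of C-β, so the ortho carbon of 1 adds to the Re face and sets (R) at the future C4. The released aldehyde 3 is trapped by the neighbouring hydroxyl as lactol 4.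

**Step 2**
Reactants: 4 (4R)-5,7-bis(benzyloxy)-4-phenylchroman-2-ol
Product: 5 (R)-5,7-bis(benzyloxy)-4-phenylchroman-2-one
Conditions: (C5H5NH)[CrO3Cl] (1.5 equiv), NaOAc, 4 Å MS, CH2Cl2, rt
Reagents that add atoms: none
Why: Lactol-to-lactone oxidation with buffered pyridinium chlorochromate (hexavalent chromium). Both C2 epimers converge on one lactone, and the benzyl ethers and the C4 methine are inert, so the stereocentre is untouched.

**Step 3**
Reactants: 5 (R)-5,7-bis(benzyloxy)-4-phenylchroman-2-one
Product: 6 (R)-5,7-bis(benzyloxy)-8-iodo-4-phenylchroman-2-one
Conditions: N-iodosuccinimide (1.05 equiv), CF3CO2H (10 mol %), MeCN, 0 °C → rt, dark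
Reagents that add atoms: N-iodosuccinimide, O=C1CCC(=O)N1I
Why: Electrophilic aromatic iodination. C8 is para to the C5 ether oxygen and ortho to the C7 ether oxygen, while C6 is para only to the acyl-deactivated O1 and sits between two benzyloxy groups, the C5 one turned toward C6 by the substituent at C4. The same preference for C8 is the established outcome for 5,7-dialkoxy-coumarins and -flavones.

**Step 4**
Reactants: 7 3,4-bis(benzyloxy)benzaldehyde
Product: 8 3,4-bis(benzyloxy)styrene
Conditions: Ph3PCH3Br, KOt-Bu, THF, 0 °C → rt
Reagents that add atoms: methyltriphenylphosphonium bromide, C[P+](c1ccccc1)(c1ccccc1)c1ccccc1.[Br-]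
Why: Wittig methylenation of an aromatic aldehyde with the non-stabilised ylide; benzyl ethers are inert.

**Step 5**
Reactants: 6 (R)-5,7-bis(benzyloxy)-8-iodo-4-phenylchroman-2-one; 8 3,4-bis(benzyloxy)styrene
Product: 9 (R)-5,7-bis(benzyloxy)-8-[(E)-3-(3,4-bis(benzyloxy)phenyl)prop-2-enoyl]-4-phenylchroman-2-one
Conditions: Pd(OAc)2 (5 mol %), di(1-adamantyl)-n-butylphosphine (10 mol %), Et3N (2 equiv), CO (10 bar), 1,4-dioxane, 100 °C
Reagents that add atoms: carbon monoxide, [C-]#[O+]
Why: Carbonylative Heck reaction; the closest known reaction type is the coupling of aryl iodides, CO and styrenes to chalcones. Pd(OAc)2 is reduced in the flask to zerovalent palladium, which inserts into the C8–I bond of 6, and CO then inserts into the aryl–palladium bond to give an aroyl complex of divalent palladium. This migration should be fast because the aryl group is electron-rich and the two ortho oxygens (O1 and the C7 benzyloxy group) crowd the metal; the same ortho groups slow direct alkene insertion into the aryl–palladium bond, so under 10 bar of CO the carbonylative channel should dominate. Styrene 8 inserts into the aroyl–palladium bond with the acyl group on the terminal carbon and the metal on the benzylic carbon, and syn β-hydride elimination gives the conjugated E enone; Et3N takes up HI and returns zerovalent palladium. No ring is closed and no stereocentre is formed. The site of acylation is fixed by the iodide and the E geometry by the elimination step. The spectators are safe: the lactone meets no nucleophile in dry dioxane with a tertiary amine, C4 has neither an acidic hydrogen nor a leaving group, and benzyl ethers are inert without hydrogen.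

**Step 6**
Reactants: 9 (R)-5,7-bis(benzyloxy)-8-[(E)-3-(3,4-bis(benzyloxy)phenyl)prop-2-enoyl]-4-phenylchroman-2-one
Product: 10 (R)-8-[(E)-3-(3,4-dihydroxyphenyl)prop-2-enoyl]-5,7-dihydroxy-4-phenylchroman-2-one
Conditions: BCl3 (8 equiv), C6HMe5 (12 equiv), CH2Cl2, −78 °C; then H2O, −78 °C → rt
Reagents that add atoms: none
Why: Lewis-acid debenzylation of aryl benzyl ethers with a cation scavenger. BCl3 activates each ether oxygen and pentamethylbenzene takes up the benzyl cation, so C6 and the catechol ring are not C-benzylated. The cold, non-nucleophilic medium keeps the lactone closed (no migration of the acyl group to C6) and leaves the enone and C4 untouched.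

## Compound list

1 | 3,5-bis(benzyloxy)phenol | Oc1cc(OCc2ccccc2)cc(OCc2ccccc2)c1 | starting material
2 | (E)-cinnamaldehyde | O=C/C=C/c1ccccc1 | starting material
3 | (R)-3-[2,4-bis(benzyloxy)-6-hydroxyphenyl]-3-phenylpropanal (not isolated) | O=CC[C@H](c1ccccc1)c1c(O)cc(OCc2ccccc2)cc1OCc1ccccc1 | intermediate
4 | (4R)-5,7-bis(benzyloxy)-4-phenylchroman-2-ol (C2 epimers) | OC1C[C@H](c2ccccc2)c2c(OCc3ccccc3)cc(OCc3ccccc3)cc2O1 | intermediate
5 | (R)-5,7-bis(benzyloxy)-4-phenylchroman-2-one | O=C1C[C@H](c2ccccc2)c2c(OCc3ccccc3)cc(OCc3ccccc3)cc2O1 | intermediate
6 | (R)-5,7-bis(benzyloxy)-8-iodo-4-phenylchroman-2-one | O=C1C[C@H](c2ccccc2)c2c(OCc3ccccc3)cc(OCc3ccccc3)c(I)c2O1 | intermediate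
7 | 3,4-bis(benzyloxy)benzaldehyde | O=Cc1ccc(OCc2ccccc2)c(OCc2ccccc2)c1 | starting material
8 | 3,4-bis(benzyloxy)styrene | C=Cc1ccc(OCc2ccccc2)c(OCc2ccccc2)c1 | intermediate
9 | (R)-5,7-bis(benzyloxy)-8-[(E)-3-(3,4-bis(benzyloxy)phenyl)prop-2-enoyl]-4-phenylchroman-2-one | O=C1C[C@H](c2ccccc2)c2c(OCc3ccccc3)cc(OCc3ccccc3)c(C(=O)/C=C/c3ccc(OCc4ccccc4)c(OCc4ccccc4)c3)c2O1 | intermediate
10 | (R)-8-[(E)-3-(3,4-dihydroxyphenyl)prop-2-enoyl]-5,7-dihydroxy-4-phenylchroman-2-one | O=C1C[C@H](c2ccccc2)c2c(O)cc(O)c(C(=O)/C=C/c3ccc(O)c(O)c3)c2O1 | target

## Step count and risks

Total: 6 steps. Longest linear sequence: 5 steps (steps 1, 2, 3, 5, 6); step 4 is the one-step side branch.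

**Step 5 (key step).** The most likely failure is loss of the carbonylative channel at the doubly ortho-substituted aryl–palladium stage: direct arylation of the styrene, hydrodeiodination, or slow alkene insertion into the hindered aroyl complex with catalyst decomposition.
Fallback, from 8 back to 9: cross-metathesis of 8 with vinylboronic acid pinacol ester (second-generation Grubbs catalyst, (H2IMes)(PCy3)Cl2Ru=CHPh, CH2Cl2, 40 °C) gives (E)-2-[2-(3,4-bis(benzyloxy)phenyl)ethenyl]-4,4,5,5-tetramethyl-1,3,2-dioxaborolane F1. A carbonylative Suzuki–Miyaura coupling of F1 with iodide 6 (Pd(dppf)Cl2, K2CO3, CO, anisole, 80 °C) then forms the same two bonds by transmetalation instead of alkene insertion, with the E geometry carried in by the boronate, and rejoins the route at 9.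

**Step 3.** Iodination may occur partly at C6, or twice, because both positions are activated and the preference for C8 rests on analogy. The isomers are distinguishable, since H6 of 6 lies between two benzyloxy groups and H8 of the unwanted isomer beside only one.
Fallback, from 1 back to 6: phenol 1 is iodinated first (N-iodosuccinimide, CH2Cl2, −40 °C). The unsymmetrical monoiodide, 3,5-bis(benzyloxy)-2-iodophenol F2, is separated from the symmetrical para isomer. It is carried through the annulation of step 1 with 2 to (4R)-5,7-bis(benzyloxy)-8-iodo-4-phenylchroman-2-ol F3, in which iodine can only be at C8 because ring closure uses the hydroxyl next to it. Oxidation as in step 2 returns to 6.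

**Step 1.** Facial selectivity may be insufficient on this bulky phenol, and alkylation at the para carbon or a second alkylation of the product may compete.
Fallback, from 1 back to 5: 1 and ethyl propiolate (Pd(OAc)2, HCO2H, NaOAc, rt) give 5,7-bis(benzyloxy)coumarin F4 by hydroarylation and lactonisation. Rhodium-catalysed asymmetric conjugate addition of PhB(OH)2 ([Rh(acac)(C2H4)2], SEGPHOS, dioxane/H2O, 60 °C) then gives lactone 5 directly. The ligand antipode is chosen for the (R) product; by analogy with simple coumarins this should be (R)-SEGPHOS.

**Step 6.** Cleavage of the four ethers may be incomplete. The boron-bound C7 oxygen may close onto the enone. Acidic work-up may open the lactone, which can then reclose on O5.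
Fallback, from 6 back to 10: the ring A ethers are removed before the enone exists, using the conditions of step 6 on 6, to give (R)-5,7-dihydroxy-8-iodo-4-phenylchroman-2-one F5. Silylation (t-BuMe2SiOTf, 2,6-lutidine, CH2Cl2, −78 → 0 °C) gives (R)-5,7-bis(tert-butyldimethylsilyloxy)-8-iodo-4-phenylchroman-2-one F6. 3,4-Dihydroxybenzaldehyde is silylated (t-BuMe2SiCl, imidazole, DMF) to 3,4-bis(tert-butyldimethylsilyloxy)benzaldehyde F7 and methylenated as in step 4 to 3,4-bis(tert-butyldimethylsilyloxy)styrene F8. The coupling of step 5 applied to F6 and F8 gives (R)-5,7-bis(tert-butyldimethylsilyloxy)-8-[(E)-3-(3,4-bis(tert-butyldimethylsilyloxy)phenyl)prop-2-enoyl]-4-phenylchroman-2-one F9. HF·pyridine in THF/pyridine at 0 °C then frees the four phenols under nearly neutral conditions and arrives at 10.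

## Further compounds

F1 | step 5 | (E)-2-[2-(3,4-bis(benzyloxy)phenyl)ethenyl]-4,4,5,5-tetramethyl-1,3,2-dioxaborolane | CC1(C)OB(/C=C/c2ccc(OCc3ccccc3)c(OCc3ccccc3)c2)OC1(C)C
F2 | step 3 | 3,5-bis(benzyloxy)-2-iodophenol | Oc1cc(OCc2ccccc2)cc(OCc2ccccc2)c1I
F3 | step 3 | (4R)-5,7-bis(benzyloxy)-8-iodo-4-phenylchroman-2-ol (C2 epimers) | OC1C[C@H](c2ccccc2)c2c(OCc3ccccc3)cc(OCc3ccccc3)c(I)c2O1
F4 | step 1 | 5,7-bis(benzyloxy)coumarin | O=C1C=Cc2c(OCc3ccccc3)cc(OCc3ccccc3)cc2O1
F5 | step 6 | (R)-5,7-dihydroxy-8-iodo-4-phenylchroman-2-one | O=C1C[C@H](c2ccccc2)c2c(O)cc(O)c(I)c2O1
F6 | step 6 | (R)-5,7-bis(tert-butyldimethylsilyloxy)-8-iodo-4-phenylchroman-2-one | O=C1C[C@H](c2ccccc2)c2c(O[Si](C)(C)C(C)(C)C)cc(O[Si](C)(C)C(C)(C)C)c(I)c2O1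
F7 | step 6 | 3,4-bis(tert-butyldimethylsilyloxy)benzaldehyde | O=Cc1ccc(O[Si](C)(C)C(C)(C)C)c(O[Si](C)(C)C(C)(C)C)c1
F8 | step 6 | 3,4-bis(tert-butyldimethylsilyloxy)styrene | C=Cc1ccc(O[Si](C)(C)C(C)(C)C)c(O[Si](C)(C)C(C)(C)C)c1
F9 | step 6 | (R)-5,7-bis(tert-butyldimethylsilyloxy)-8-[(E)-3-(3,4-bis(tert-butyldimethylsilyloxy)phenyl)prop-2-enoyl]-4-phenylchroman-2-one | O=C1C[C@H](c2ccccc2)c2c(O[Si](C)(C)C(C)(C)C)cc(O[Si](C)(C)C(C)(C)C)c(C(=O)/C=C/c3ccc(O[Si](C)(C)C(C)(C)C)c(O[Si](C)(C)C(C)(C)C)c3)c2O1
A1 | alternative 1 | (R)-2-[3-(tert-butyldimethylsilyloxy)-1-phenylpropyl]-5-ethoxy-4-[1-(tert-butyldimethylsilyloxy)ethyl]-3-(triisopropylsilyloxy)phenol | CC(C)(C)[Si](C)(C)OCC[C@H](c1ccccc1)c1c(O)cc(OCC)c(C(C)O[Si](C)(C)C(C)(C)C)c1O[Si](C(C)C)(C(C)C)C(C)C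
A2 | alternative 1 | 3-ethoxy-2-[1-(tert-butyldimethylsilyloxy)ethyl]cyclobut-2-en-1-one | CCOC1=C(C(C)O[Si](C)(C)C(C)(C)C)C(=O)C1
A3 | alternative 1 | (R)-tert-butyldimethyl{[3-phenyl-5-(triisopropylsilyloxy)pent-4-yn-1-yl]oxy}silane | CC(C)[Si](C(C)C)(C(C)C)OC#C[C@@H](c1ccccc1)CCO[Si](C)(C)C(C)(C)C
A4 | alternative 2 | (R)-8-acetyl-5,7-dimethoxy-4-phenylchroman-2-one | O=C1C[C@H](c2ccccc2)c2c(OC)cc(OC)c(C(C)=O)c2O1
A5 | alternative 2 | 1-[2-hydroxy-4,6-dimethoxy-3-(1-phenylethenyl)phenyl]ethan-1-one | C=C(c1ccccc1)c1c(OC)cc(OC)c(C(C)=O)c1O
A6 | alternative 3 | (R)-5,7-dimethoxy-4-phenylchroman-2-one | O=C1C[C@H](c2ccccc2)c2c(OC)cc(OC)cc2O1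
A7 | alternative 3 | 3,5-dimethoxy-2-[phenyl(4-methylphenylsulfonyl)methyl]phenol | COc1cc(O)c(C(c2ccccc2)S(=O)(=O)c2ccc(C)cc2)c(OC)c1
A8 | alternative 3 | 4-nitrophenyl acetate | CC(=O)Oc1ccc([N+](=O)[O-])cc1
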